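**Plan**

- Retrosynthesis: the three O-benzyl groups come off last and the C4 carbinol goes back to a ketone. The pyranone is then cut at C5–C6, the open-chain ether at O1–C6, the enol acetate at its C4–O bond (back to an alkyne), and the chain at C2–C3 (aldehyde plus a propargyl unit).
- Forward: eugenol is turned into a 3-arylpropanal, C2–C3 is made by asymmetric propargylation, and O1–C6 by Williamson etherification with a 3,4,5-trioxygenated benzyl bromide made from 3,4-dihydroxy-5-methoxybenzaldehyde. Acetic acid is then added to the alkyne, and the only ring of the target, the tetrahydropyran, closes last at C5–C6.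
- Enabling feature: C6 of the pyran (O1, C2 arylethyl, C4–OH, C6 aryl) is benzylic to the trioxygenated ring and bonded to O1, so in the open-chain benzyl ether its C–H can leave as hydride. C5 and C4 are the terminal and the oxygen-bearing carbon of an enol acetate that traps the resulting cation.
- Stereochemistry: C2 (S) comes from catalyst control in the propargylation, C6 (S) from C2 through a chair transition state in the ring closure (2,6-cis), and C4 (R) from axial hydride attack on the ketone (equatorial alcohol, all-cis).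

Key step: step 10

Assumption: the (R)-BINOL/Ti(OiPr)4 catalyst is taken to direct the allenylstannane to the same aldehyde face (Re for an unbranched aliphatic aldehyde) as it directs allyltributylstannane in the Keck allylation; allenyltributylstannane is taken as a purchased reagent.

**Route**

Step 1
Reactants: 1 eugenol (4-allyl-2-methoxyphenol)
Product: 2 4-allyl-1-(benzyloxy)-2-methoxybenzene
Conditions: BnBr, K2CO3, DMF, rt
Reagents that add atoms: benzyl bromide, BrCc1ccccc1
Why: Williamson ether synthesis, in which the phenoxide formed with K2CO3 displaces bromide from benzyl bromide (SN2) and the benzyl ether masks the phenol until the final hydrogenolysis.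

Step 2
Reactants: 2 4-allyl-1-(benzyloxy)-2-methoxybenzene
Product: 4 3-[4-(benzyloxy)-3-methoxyphenyl]propan-1-ol, via alkylborane 3 (not isolated)
Conditions: 9-BBN, THF, 0 °C to rt; then NaOH, H2O2, H2O, 0 °C to rt
Reagents that add atoms: hydrogen peroxide, OO
Why: Brown hydroboration–oxidation, in which the bulky 9-BBN places boron on the terminal carbon of the allyl group and alkaline H2O2 replaces boron by hydroxyl to give the anti-Markovnikov primary alcohol.

Step 3
Reactants: 4 3-[4-(benzyloxy)-3-methoxyphenyl]propan-1-ol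
Product: 5 3-[4-(benzyloxy)-3-methoxyphenyl]propanal
Conditions: PhI(OAc)2, TEMPO (cat.), CH2Cl2, rt
Reagents that add atoms: none
Why: TEMPO-catalysed oxidation of a primary alcohol with PhI(OAc)2 as terminal oxidant, which stops at the aldehyde and leaves the electron-rich arene and the benzyl ether untouched.

Step 4
Reactants: 5 3-[4-(benzyloxy)-3-methoxyphenyl]propanal; 6 allenyltributylstannane
Product: 8 (3S)-1-[4-(benzyloxy)-3-methoxyphenyl]hex-5-yn-3-ol, via tributylstannyl ether 7 (not isolated)
Conditions: (R)-BINOL (cat.), Ti(OiPr)4 (cat.), 4 Å MS, CH2Cl2, −20 °C; then aq. NaHCO3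
Reagents that add atoms: none
Why: Keck-type catalytic asymmetric propargylation, in which the BINOL–titanium Lewis acid activates the aldehyde and the allenylstannane adds by an SE2′ process to give the homopropargylic alcohol, the (R)-ligand directing attack to the Re face of the aldehyde and so setting the (S) centre that becomes C2 of the pyran.

Step 5
Reactants: 9 3,4-dihydroxy-5-methoxybenzaldehyde
Product: 10 3,4-bis(benzyloxy)-5-methoxybenzaldehyde
Conditions: BnBr, K2CO3, DMF, 60 °C
Reagents that add atoms: benzyl bromide, BrCc1ccccc1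
Why: twofold Williamson ether synthesis on the catechol, which the aldehyde tolerates.

Step 6
Reactants: 10 3,4-bis(benzyloxy)-5-methoxybenzaldehyde
Product: 11 [3,4-bis(benzyloxy)-5-methoxyphenyl]methanol
Conditions: NaBH4, MeOH/THF, 0 °C
Reagents that add atoms: none
Why: borohydride reduction of an aromatic aldehyde to the benzylic alcohol, to which aryl benzyl ethers are inert.

Step 7
Reactants: 11 [3,4-bis(benzyloxy)-5-methoxyphenyl]methanol
Product: 12 1,2-bis(benzyloxy)-5-(bromomethyl)-3-methoxybenzene
Conditions: PBr3, Et2O, 0 °C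
Reagents that add atoms: phosphorus tribromide, BrP(Br)Br
Why: standard bromination of a primary benzylic alcohol with PBr3 (activation of the hydroxyl and SN2 displacement by bromide), giving a 3,4,5-trialkoxybenzyl bromide that is stable enough to be used directly.

Step 8
Reactants: 8 (3S)-1-[4-(benzyloxy)-3-methoxyphenyl]hex-5-yn-3-ol; 12 1,2-bis(benzyloxy)-5-(bromomethyl)-3-methoxybenzene
Product: 14 (3S)-3-{[3,4-bis(benzyloxy)-5-methoxyphenyl]methoxy}-1-[4-(benzyloxy)-3-methoxyphenyl]hex-5-yne, via sodium alkoxide 13 (not isolated)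
Conditions: NaH, THF/DMF, 0 °C; then 12, Bu4NI (cat.), 0 °C to rt
Reagents that add atoms: none
Why: Williamson ether synthesis, in which NaH converts the secondary alcohol into alkoxide 13 and this displaces bromide from the benzylic bromide under iodide catalysis, so the C–O bond of the stereocentre is not touched and the (S) configuration is kept.

Step 9
Reactants: 14 (3S)-3-{[3,4-bis(benzyloxy)-5-methoxyphenyl]methoxy}-1-[4-(benzyloxy)-3-methoxyphenyl]hex-5-yne
Product: 15 (4S)-6-[4-(benzyloxy)-3-methoxyphenyl]-4-{[3,4-bis(benzyloxy)-5-methoxyphenyl]methoxy}hex-1-en-2-yl acetate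
Conditions: AcOH, [Ru(p-cymene)Cl2]2 (cat.), tri(2-furyl)phosphine (cat.), Na2CO3 (cat.), toluene, 80 °C
Reagents that add atoms: acetic acid, CC(=O)O
Why: ruthenium-catalysed Markovnikov hydro-acyloxylation of a terminal alkyne, in which acetic acid adds across the triple bond with the acetate on the internal carbon to give the 2-acetoxy-1-alkene that serves as the nucleophile of the ring closure.

Step 10
Reactants: 15 (4S)-6-[4-(benzyloxy)-3-methoxyphenyl]-4-{[3,4-bis(benzyloxy)-5-methoxyphenyl]methoxy}hex-1-en-2-yl acetate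
Product: 18 (2S,6S)-2-{2-[4-(benzyloxy)-3-methoxyphenyl]ethyl}-6-[3,4-bis(benzyloxy)-5-methoxyphenyl]oxan-4-one (2,6-cis ketone), via oxocarbenium ion 16 (not isolated), via O-acetyl oxocarbenium ion 17 (not isolated)
Conditions: DDQ, 2,6-dichloropyridine, 4 Å MS, ClCH2CH2Cl, rt; then aq. NaHCO3
Reagents that add atoms: none
Why: DDQ takes an electron from the trioxygenated benzyl ether and then a hydrogen atom from its O–CH2 group, a net hydride abstraction that gives the (E)-aryl oxocarbenium ion 16; the enol acetate attacks this through its terminal carbon, and the O-acetyl oxocarbenium ion 17 then loses its acetyl group to leave the 4-ketone. The reaction type is the known DDQ-mediated oxidative C–H cyclisation of electron-rich benzylic ethers onto enol acetates, a Prins-type closure started by C–H cleavage. The tetrahydropyran closes by a 6-endo-trig attack that forms C5–C6 through a chair. The new stereocentre C6 is controlled by the existing C2 centre: the aryl group of the (E)-oxocarbenium ion and the C2 arylethyl chain both sit equatorial in the chair, which should give the 2,6-cis (2S,6S) ketone. The step needs site selectivity for the ether CH2 over the ArCH2 group of the guaiacyl chain and the three PhCH2O groups; only the ether CH2 gives a cation stabilised by both an oxygen lone pair and the electron-rich ring, and the phenyl rings of the benzyl groups are too electron-poor to be oxidised. Molecular sieves keep water from hydrolysing the cation and 2,6-dichloropyridine buffers the acid that is formed.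

Step 11
Reactants: 18 (2S,6S)-2-{2-[4-(benzyloxy)-3-methoxyphenyl]ethyl}-6-[3,4-bis(benzyloxy)-5-methoxyphenyl]oxan-4-one
Product: 19 (2S,4R,6S)-2-{2-[4-(benzyloxy)-3-methoxyphenyl]ethyl}-6-[3,4-bis(benzyloxy)-5-methoxyphenyl]oxan-4-ol (all-cis)
Conditions: NaBH4, MeOH, −20 °C
Reagents that add atoms: none
Why: hydride reduction of a conformationally fixed cyclic ketone, in which the small borohydride attacks the chair held by the two equatorial substituents from the axial direction and should give the equatorial (4R) alcohol, cis to both ring substituents.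

Step 12
Reactants: 19 (2S,4R,6S)-2-{2-[4-(benzyloxy)-3-methoxyphenyl]ethyl}-6-[3,4-bis(benzyloxy)-5-methoxyphenyl]oxan-4-ol
Product: 20 (2S,4R,6S)-2-[2-(4-hydroxy-3-methoxyphenyl)ethyl]-6-(3,4-dihydroxy-5-methoxyphenyl)oxan-4-ol (CNP0399218.1)
Conditions: H2 (1 atm), Pd/C, EtOAc/MeOH, rt
Reagents that add atoms: none
Why: catalytic hydrogenolysis of the three aryl benzyl ethers on Pd/C, which should be faster than cleavage of the secondary, hindered ring C6–O1 bond when the reaction is run in a neutral solvent and stopped at full debenzylation.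

**Compound list**

1 | eugenol (4-allyl-2-methoxyphenol) | C=CCc1ccc(O)c(OC)c1 | starting material
2 | 4-allyl-1-(benzyloxy)-2-methoxybenzene | C=CCc1ccc(OCc2ccccc2)c(OC)c1 | intermediate
3 | 9-{3-[4-(benzyloxy)-3-methoxyphenyl]propyl}-9-borabicyclo[3.3.1]nonane | COc1cc(CCCB2C3CCCC2CCC3)ccc1OCc1ccccc1 | intermediate
4 | 3-[4-(benzyloxy)-3-methoxyphenyl]propan-1-ol | COc1cc(CCCO)ccc1OCc1ccccc1 | intermediate
5 | 3-[4-(benzyloxy)-3-methoxyphenyl]propanal | COc1cc(CCC=O)ccc1OCc1ccccc1 | intermediate
6 | allenyltributylstannane (tributyl(propa-1,2-dienyl)stannane) | C=C=C[Sn](CCCC)(CCCC)CCCC | starting material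
7 | tributylstannyl ether of 8, (3S)-configured | COc1cc(CC[C@H](O[Sn](CCCC)(CCCC)CCCC)CC#C)ccc1OCc1ccccc1 | intermediate
8 | (3S)-1-[4-(benzyloxy)-3-methoxyphenyl]hex-5-yn-3-ol | COc1cc(CC[C@H](O)CC#C)ccc1OCc1ccccc1 | intermediate
9 | 3,4-dihydroxy-5-methoxybenzaldehyde | COc1cc(C=O)cc(O)c1O | starting material
10 | 3,4-bis(benzyloxy)-5-methoxybenzaldehyde | COc1cc(C=O)cc(OCc2ccccc2)c1OCc1ccccc1 | intermediate
11 | [3,4-bis(benzyloxy)-5-methoxyphenyl]methanol | COc1cc(CO)cc(OCc2ccccc2)c1OCc1ccccc1 | intermediate
12 | 1,2-bis(benzyloxy)-5-(bromomethyl)-3-methoxybenzene | COc1cc(CBr)cc(OCc2ccccc2)c1OCc1ccccc1 | intermediate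
13 | sodium alkoxide of 8, (3S)-configured | [Na+].COc1cc(CC[C@H]([O-])CC#C)ccc1OCc1ccccc1 | intermediate
14 | (3S)-3-{[3,4-bis(benzyloxy)-5-methoxyphenyl]methoxy}-1-[4-(benzyloxy)-3-methoxyphenyl]hex-5-yne | COc1cc(CC[C@H](OCc2cc(OC)c(OCc3ccccc3)c(OCc3ccccc3)c2)CC#C)ccc1OCc1ccccc1 | intermediate
15 | (4S)-6-[4-(benzyloxy)-3-methoxyphenyl]-4-{[3,4-bis(benzyloxy)-5-methoxyphenyl]methoxy}hex-1-en-2-yl acetate | COc1cc(CC[C@H](OCc2cc(OC)c(OCc3ccccc3)c(OCc3ccccc3)c2)CC(=C)OC(C)=O)ccc1OCc1ccccc1 | intermediate
16 | (E)-aryl oxocarbenium ion formed from 15 by loss of hydride from the ArCH2–O carbon, (S) at the carbinol carbon | COc1cc(CC[C@@H](CC(=C)OC(C)=O)/[O+]=C/c2cc(OC)c(OCc3ccccc3)c(OCc3ccccc3)c2)ccc1OCc1ccccc1 | intermediate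
17 | cyclised O-acetyl oxocarbenium ion, (2S,6S), acetyl still on the C4 oxygen | COc1cc(CC[C@H]2CC(=[O+]C(C)=O)C[C@@H](c3cc(OC)c(OCc4ccccc4)c(OCc4ccccc4)c3)O2)ccc1OCc1ccccc1 | intermediate
18 | (2S,6S)-2-{2-[4-(benzyloxy)-3-methoxyphenyl]ethyl}-6-[3,4-bis(benzyloxy)-5-methoxyphenyl]oxan-4-one (2,6-cis) | COc1cc(CC[C@H]2CC(=O)C[C@@H](c3cc(OC)c(OCc4ccccc4)c(OCc4ccccc4)c3)O2)ccc1OCc1ccccc1 | intermediate
19 | (2S,4R,6S)-2-{2-[4-(benzyloxy)-3-methoxyphenyl]ethyl}-6-[3,4-bis(benzyloxy)-5-methoxyphenyl]oxan-4-ol (all-cis) | COc1cc(CC[C@H]2C[C@@H](O)C[C@@H](c3cc(OC)c(OCc4ccccc4)c(OCc4ccccc4)c3)O2)ccc1OCc1ccccc1 | intermediate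
20 | (2S,4R,6S)-2-[2-(4-hydroxy-3-methoxyphenyl)ethyl]-6-(3,4-dihydroxy-5-methoxyphenyl)oxan-4-ol (CNP0399218.1) | COc1cc(CC[C@H]2C[C@@H](O)C[C@@H](c3cc(O)c(O)c(OC)c3)O2)ccc1O | target

**Step count**

Total step count: 12 (steps 1–4 chain fragment, steps 5–7 benzyl bromide, steps 8–12 after the union).
Longest linear sequence: 9 steps (steps 1–4 and 8–12, from eugenol).

**Steps most likely to fail**

1. Step 10 (oxidative cyclisation). What may go wrong: hydride loss at the wrong benzylic site (the ArCH2 group of the guaiacyl chain), hydrolysis of the oxocarbenium ion by traces of water before the enol acetate traps it, or further oxidation of the product at C6. The fallback sets out from alkynol 8 and aldehyde 10 and comes back to the route at alcohol 19. Semi-hydrogenation of 8 with H2 over Pd/CaCO3 poisoned with Pb(OAc)2 and quinoline should give the homoallylic alcohol (3S)-1-[4-(benzyloxy)-3-methoxyphenyl]hex-5-en-3-ol F1. A Prins cyclisation of F1 with aldehyde 10 in CF3CO2H/CH2Cl2 should close the same ring through an all-equatorial chair, forming O1–C6 and C5–C6, and give the all-cis (2S,4R,6S)-2-{2-[4-(benzyloxy)-3-methoxyphenyl]ethyl}-6-[3,4-bis(benzyloxy)-5-methoxyphenyl]oxan-4-yl trifluoroacetate F2. Methanolysis of F2 with K2CO3 in MeOH then gives 19, so that steps 8 to 11 are bypassed.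

2. Step 4 (asymmetric propargylation). What may go wrong: poor facial selectivity on the unbranched aliphatic aldehyde, slow turnover of the titanium catalyst, or formation of the allenyl carbinol by direct transfer without allylic shift. The fallback sets out from aldehyde 5 and comes back at alkynol 8. Corey–Chaykovsky methylenation of 5 with trimethylsulfonium iodide and NaH in DMSO/THF should give the racemic epoxide 2-{2-[4-(benzyloxy)-3-methoxyphenyl]ethyl}oxirane F3. Jacobsen hydrolytic kinetic resolution with the (S,S) enantiomer of the (salen)Co(OAc) catalyst, whose ligand is N,N′-bis(3,5-di-tert-butylsalicylidene)-1,2-cyclohexanediamine, and 0.55 equiv of water should hydrolyse the (R)-epoxide and leave (2S)-2-{2-[4-(benzyloxy)-3-methoxyphenyl]ethyl}oxirane F4. Opening of F4 at its CH2 terminus with lithium acetylide–ethylenediamine complex in DMSO gives 8 with the stereocentre untouched. At most half of F3 can be carried on.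

3. Step 12 (hydrogenolysis). What may go wrong: hydrogenolysis of the ring C6–O1 bond, which is benzylic to an electron-rich arene, during or after the debenzylation, which would open the pyran. The fallback sets out from ketone 18 and comes back at the target 20. The benzyl ethers are cleaved without hydrogen by BCl3 with pentamethylbenzene as cation scavenger in CH2Cl2 at −78 °C, at the ketone stage where the carbonyl group disfavours ionisation at C6. This should give (2S,6S)-2-[2-(4-hydroxy-3-methoxyphenyl)ethyl]-6-(3,4-dihydroxy-5-methoxyphenyl)oxan-4-one F5. Reduction of F5 with NaBH4 in MeOH at −20 °C, by the same axial attack as in step 11, then gives 20.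

Further compounds
F1 | step 10 | (3S)-1-[4-(benzyloxy)-3-methoxyphenyl]hex-5-en-3-ol | COc1cc(CC[C@H](O)CC=C)ccc1OCc1ccccc1
F2 | step 10 | (2S,4R,6S)-2-{2-[4-(benzyloxy)-3-methoxyphenyl]ethyl}-6-[3,4-bis(benzyloxy)-5-methoxyphenyl]oxan-4-yl trifluoroacetate | COc1cc(CC[C@H]2C[C@@H](OC(=O)C(F)(F)F)C[C@@H](c3cc(OC)c(OCc4ccccc4)c(OCc4ccccc4)c3)O2)ccc1OCc1ccccc1
F3 | step 4 | racemic 2-{2-[4-(benzyloxy)-3-methoxyphenyl]ethyl}oxirane | COc1cc(CCC2CO2)ccc1OCc1ccccc1
F4 | step 4 | (2S)-2-{2-[4-(benzyloxy)-3-methoxyphenyl]ethyl}oxirane | COc1cc(CC[C@H]2CO2)ccc1OCc1ccccc1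
F5 | step 12 | (2S,6S)-2-[2-(4-hydroxy-3-methoxyphenyl)ethyl]-6-(3,4-dihydroxy-5-methoxyphenyl)oxan-4-one | COc1cc(CC[C@H]2CC(=O)C[C@@H](c3cc(O)c(O)c(OC)c3)O2)ccc1O
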